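**Retrosynthetic overview**

1. Feature: in the butenolide ring (O1, C2 carbonyl, C3, C4, C5; exocyclic C6 = CHI; carbinol C1' on C3) the carbonyl carbon C2 and the bromine on C4 are trans across C3=C4. This is the pattern that anti addition of I–Br leaves on an alkyne, so C2 is traced back to CO taking the place of an iodine on C3.
2. Target 11 ⇒ hydroxy enynoic acid 10 by iodolactonisation (O1–C5 and C6–I, 5-exo-dig). The butenolide is the only ring and is closed last.
3. 10 ⇒ silylated acid 9 ⇒ (E)-bromo-iodo enyne 7 by disconnection of C2–C3 (hydroxycarbonylation of the C3–I bond, C4–Br kept).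
4. 7 ⇒ diyne 5 (anti I–Br addition across C3≡C4) ⇒ (R)-hex-1-yn-3-ol 2 + bromoalkyne 3 (C4–C5, Cadiot–Chodkiewicz); C1' comes from lipase resolution of 1.

Key step: step 5

Assumption: the lipase is taken to follow its usual size rule with 1 (ethynyl in the small pocket, propyl in the large one), so that the (S)-alcohol is acetylated and the (R)-alcohol is the one left behind.

**Route**

Step 1
Reactants: 1 rac-hex-1-yn-3-ol
Product: 2 (R)-hex-1-yn-3-ol
Conditions: Novozym 435 (immobilised Candida antarctica lipase B), vinyl acetate, hexane, 30 °C, taken just past half conversion; chromatography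
Reagents that add atoms: none
Why: Lipase-catalysed kinetic resolution by irreversible transesterification, in which the enzyme should acetylate the (S)-alcohol and leave the (R)-alcohol, so that the only stereocentre, C1', is selected here and its enantiomeric purity rises as conversion passes one half.

Step 2
Reactants: 2 (R)-hex-1-yn-3-ol; 3 (bromoethynyl)triisopropylsilane
Product: 4 (R)-1-(triisopropylsilyl)octa-1,3-diyn-5-ol
Conditions: CuCl (5 mol %), NH2OH·HCl, 30% aq. n-BuNH2, Et2O, 0 °C → rt
Reagents that add atoms: none
Why: Cadiot–Chodkiewicz coupling, in which the copper acetylide of 2 displaces bromide from 3 to form the C4–C5 bond of the unsymmetrical diyne while the hydroxylamine salt keeps copper monovalent and so holds back homocoupling, the stereocentre not being touched.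

Step 3
Reactants: 4 (R)-1-(triisopropylsilyl)octa-1,3-diyn-5-ol
Product: 5 (R)-5-(tert-butyldimethylsilyloxy)-1-(triisopropylsilyl)octa-1,3-diyne
Conditions: t-BuMe2SiCl, imidazole, DMF, rt
Reagents that add atoms: tert-butyldimethylsilyl chloride, CC(C)(C)[Si](C)(C)Cl
Why: Imidazole-promoted silylation of a secondary alcohol, which masks the hydroxyl before the halogenation and keeps the oxygen from intercepting the acylpalladium in step 5.

Step 4
Reactants: 5 (R)-5-(tert-butyldimethylsilyloxy)-1-(triisopropylsilyl)octa-1,3-diyne; 6 iodine monobromide
Product: 7 (R,E)-[3-bromo-5-(tert-butyldimethylsilyloxy)-4-iodooct-3-en-1-yn-1-yl]triisopropylsilane (I on C3 next to the carbinol, Br on C4, I and Br trans)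
Conditions: IBr (1.05 equiv), CH2Cl2, −78 → 0 °C, dark; aq. Na2S2O3
Reagents that add atoms: none
Why: Electrophilic anti iodobromination of an alkyne, in which iodine should add to C3 of the inner alkyne and bromide should open the iodonium ion from the opposite face at C4, where the charge is delocalised into the C5≡C6 bond and not opposed inductively by the C1' oxygen as it is at C3, while the triisopropylsilyl group shields the outer alkyne, so that I and Br end up trans and Br cis to C1'.

Step 5
Reactants: 7 (R,E)-[3-bromo-5-(tert-butyldimethylsilyloxy)-4-iodooct-3-en-1-yn-1-yl]triisopropylsilane; 8 carbon monoxide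
Product: 9 (R,E)-3-bromo-2-[1-(tert-butyldimethylsilyloxy)butyl]-5-(triisopropylsilyl)pent-2-en-4-ynoic acid (carboxyl cis to the alkynyl group)
Conditions: Pd(OAc)2 (5 mol %), PPh3 (20 mol %), CO (10 bar), Et3N, DMF–H2O 9:1, 50 °C; dilute HCl work-up
Reagents that add atoms: water, O
Why: Zerovalent palladium, formed in the flask from Pd(OAc)2 and PPh3 under CO, adds oxidatively into the C3–I bond with retention of geometry, CO inserts to give an acylpalladium iodide, and water with Et3N cleaves it to the acid and returns the catalyst. The closest known reaction type is the Heck-type hydroxycarbonylation of alkenyl iodides, together with the iodide-selective couplings of (E)-1-bromo-2-iodoalkenes. No ring closes here: the carboxyl is only placed cis to the C5≡C6 alkyne, whose triisopropylsilyl cap keeps the carboxylate from adding at this stage. No stereocentre is formed; C1' is not involved, and the C3=C4 geometry is carried through because oxidative addition, migratory insertion and acyl cleavage all retain it. Two selectivities are needed: C3–I over C4–Br, secured by the weaker C–I bond and a temperature at which PPh3-ligated palladium leaves alkenyl bromides alone, and capture of the alkenylpalladium by CO in preference to anti loss of bromide back to diyne 5, secured by the CO pressure and by the trans placing of Pd and Br, which rules out a syn elimination.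

Step 6
Reactants: 9 (R,E)-3-bromo-2-[1-(tert-butyldimethylsilyloxy)butyl]-5-(triisopropylsilyl)pent-2-en-4-ynoic acid
Product: 10 (R,E)-3-bromo-2-(1-hydroxybutyl)pent-2-en-4-ynoic acid
Conditions: Bu4NF (4 equiv), THF, 0 °C → rt; cold dilute HCl work-up
Reagents that add atoms: none
Why: Fluoride-induced desilylation, in which fluoride cleaves both the C(sp)–Si and the O–Si bond while the substrate sits as its carboxylate and is thereby protected from conjugate attack at C4, neither the alkene geometry nor C1' being affected.

Step 7
Reactants: 10 (R,E)-3-bromo-2-(1-hydroxybutyl)pent-2-en-4-ynoic acid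
Product: 11 (R,E)-4-bromo-3-(1-hydroxybutyl)-5-(iodomethylidene)furan-2(5H)-one
Conditions: I2 (3 equiv), NaHCO3 (3 equiv), MeCN, 0 °C → rt, dark; aq. Na2S2O3
Reagents that add atoms: iodine, II
Why: Iodolactonisation of a (Z)-2-en-4-ynoic acid, in which the carboxylate oxygen should open the iodonium ion of the terminal alkyne at the internal carbon C5 in the 5-exo-dig mode and anti to iodine, giving the ring O1–C2–C3–C4–C5 and the E iodomethylidene (I trans to O1), while the C1' hydroxyl, trans to the alkyne across C3=C4, cannot reach it.

**Compound list**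

1 | rac-hex-1-yn-3-ol | CCCC(O)C#C | starting material
2 | (R)-hex-1-yn-3-ol | CCC[C@@H](O)C#C | intermediate
3 | (bromoethynyl)triisopropylsilane | CC(C)[Si](C#CBr)(C(C)C)C(C)C | starting material
4 | (R)-1-(triisopropylsilyl)octa-1,3-diyn-5-ol | CCC[C@@H](O)C#CC#C[Si](C(C)C)(C(C)C)C(C)C | intermediate
5 | (R)-5-(tert-butyldimethylsilyloxy)-1-(triisopropylsilyl)octa-1,3-diyne | CCC[C@@H](O[Si](C)(C)C(C)(C)C)C#CC#C[Si](C(C)C)(C(C)C)C(C)C | intermediate
6 | iodine monobromide | BrI | starting material
7 | (R,E)-[3-bromo-5-(tert-butyldimethylsilyloxy)-4-iodooct-3-en-1-yn-1-yl]triisopropylsilane | CCC[C@@H](O[Si](C)(C)C(C)(C)C)/C(I)=C(\Br)C#C[Si](C(C)C)(C(C)C)C(C)C | intermediate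
8 | carbon monoxide | [C-]#[O+] | starting material
9 | (R,E)-3-bromo-2-[1-(tert-butyldimethylsilyloxy)butyl]-5-(triisopropylsilyl)pent-2-en-4-ynoic acid | CCC[C@@H](O[Si](C)(C)C(C)(C)C)/C(C(=O)O)=C(\Br)C#C[Si](C(C)C)(C(C)C)C(C)C | intermediate
10 | (R,E)-3-bromo-2-(1-hydroxybutyl)pent-2-en-4-ynoic acid | CCC[C@@H](O)/C(C(=O)O)=C(\Br)C#C | intermediate
11 | (R,E)-4-bromo-3-(1-hydroxybutyl)-5-(iodomethylidene)furan-2(5H)-one | CCC[C@@H](O)C1=C(Br)/C(=C\I)OC1=O | target

**Count**

Total steps: 7. Longest linear sequence: 7 steps (1 → 11); compounds 3, 6 and 8 enter as single partners.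

**Steps most likely to fail**

1. Step 5 (key step). The crowded, tetrasubstituted C3–palladium bond may take up CO slowly. The alkenylpalladium can then lose bromide and return diyne 5. If heat is used to force turnover, palladium may also insert into the C4–Br bond of the product, which has become a carbonyl-activated β-bromoacrylate, and carbonylate a second time. The fallback sets out from 7 and returns at 9; it brings C2 in at the alcohol oxidation level without CO. Stille coupling of 7 with (tributylstannyl)methanol (Pd2(dba)3, AsPh3, CuI, DMF, 45 °C) at the C3–I bond should give (R,Z)-3-bromo-2-[1-(tert-butyldimethylsilyloxy)butyl]-5-(triisopropylsilyl)pent-2-en-4-yn-1-ol F1, whose C4–Br bond is not activated by a carbonyl group. Oxidation with MnO2 in CH2Cl2 should give (R,E)-3-bromo-2-[1-(tert-butyldimethylsilyloxy)butyl]-5-(triisopropylsilyl)pent-2-en-4-ynal F2. Pinnick oxidation (NaClO2, NaH2PO4, 2-methylbut-2-ene, t-BuOH–H2O) should then give acid 9.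

2. Step 4. I–Br may attack the silylated outer alkyne in competition with the inner one, the iodonium ion may be opened at C3 instead of C4, or a second addition may follow; each would cost the halogen pattern on which step 5 depends. The fallback sets out from 4 and returns at 7; it reverses the order of halogenation and silylation. The free diynol 4 is treated with IBr (CH2Cl2, −78 °C, dark). The small hydroxyl shields C3≡C4 far less than the silyl ether does, and it can carry iodine to the neighbouring alkyne as a transient O–I species. This should give (R,E)-3-bromo-4-iodo-1-(triisopropylsilyl)oct-3-en-1-yn-5-ol F3. Silylation with t-BuMe2SiOTf and 2,6-lutidine (CH2Cl2, −78 °C) should then give 7.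

3. Step 7. The alkyne of 10 is conjugated to an electron-poor bromoacrylate and may react only slowly with iodine. A slow reaction leaves room for closure in the 6-endo mode to a 5-iodopyran-2-one and for iodine-promoted equilibration of the E iodomethylidene to its Z isomer. The fallback sets out from 10 and returns at 11; it separates ring closure from iodination. The sodium salt of 10 (NaHCO3) is cyclised with Hg(OAc)2 in aqueous MeCN and the product is treated with NaCl. Oxymercuration by divalent mercury is anti and places oxygen on the internal carbon, so this should give chloro{(E)-[3-bromo-4-((R)-1-hydroxybutyl)-5-oxofuran-2(5H)-ylidene]methyl}mercury F4, with Hg trans to O1. Iododemercuration with I2 (CH2Cl2, 0 °C, short contact, dark) replaces mercury with retention and should give 11.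

**Further compounds**

F1 | step 5 | (R,Z)-3-bromo-2-[1-(tert-butyldimethylsilyloxy)butyl]-5-(triisopropylsilyl)pent-2-en-4-yn-1-ol | CCC[C@@H](O[Si](C)(C)C(C)(C)C)/C(CO)=C(\Br)C#C[Si](C(C)C)(C(C)C)C(C)C
F2 | step 5 | (R,E)-3-bromo-2-[1-(tert-butyldimethylsilyloxy)butyl]-5-(triisopropylsilyl)pent-2-en-4-ynal | CCC[C@@H](O[Si](C)(C)C(C)(C)C)/C(C=O)=C(\Br)C#C[Si](C(C)C)(C(C)C)C(C)C
F3 | step 4 | (R,E)-3-bromo-4-iodo-1-(triisopropylsilyl)oct-3-en-1-yn-5-ol | CCC[C@@H](O)/C(I)=C(\Br)C#C[Si](C(C)C)(C(C)C)C(C)C
F4 | step 7 | chloro{(E)-[3-bromo-4-((R)-1-hydroxybutyl)-5-oxofuran-2(5H)-ylidene]methyl}mercury | CCC[C@@H](O)C1=C(Br)/C(=C\[Hg]Cl)OC1=O
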